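**Plan**

1. Retrosynthesis: the 5,5′-biaryl bond is cut first (Suzuki–Miyaura) into an oxolane half and a tetralin half. The tetralin is then opened at the bond from its aryl-bearing carbon C1 to the fused arene (retro-Friedel–Crafts), so both halves are one bromo-oxolane monomer, 19.
2. In the oxolane ring of 19 (O1–C2–C3–C4–C5) the hydrogens on C2 and C3 are removed (retro-hydrogenation), then the CH2OH carbon on C3 (retro-formylation). The C2=C3 bond of the resulting 4,5-dihydrofuran is cut last, to an aroate ester on the C5 oxygen and a vinyl group on C4; the ester goes back to a vinyl epoxide and a benzoic acid.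
3. Enabling feature: C2 carries both the ring oxygen O1 and an aryl group, so one oxidation level up it is the carbonyl carbon of an aroate of the C5–O unit. C3 is the neighbour of the quaternary carbinol carbon C4, which can carry a vinyl group, so an ester–olefin ring-closing metathesis closes the five-membered ring through C2=C3.
4. Forward order: allylic alcohol → epoxy alcohol → vinyl epoxide → hydroxy ester → dihydrofuran ring (step 10) → C3 formylation and reduction → hydrogenation to oxolane 19 → one part of 19 to the tetralin, the other to the boronate → biaryl coupling → debenzylation.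
5. Stereochemistry: C4 comes from the Sharpless asymmetric epoxidation. C2 and C3 come from delivery of H2 to the C4–OH face of the tetrasubstituted C2=C3 bond, which puts aryl, CH2OH and arylmethyl all cis. Tetralin C1 is set in the Friedel–Crafts closure (aryl trans to the neighbouring CH2OH); its other two centres are inherited from 19.

Key step: step 10

Abbreviations: ArBr = 4-(benzyloxy)-3-bromo-5-methoxyphenyl; ArG = 4-(benzyloxy)-3-methoxyphenyl.

Remark: the oxolane is numbered O1, C2 (aryl), C3 (CH2OH), C4 (OH, arylmethyl), C5 throughout; both halves of the target have the same configuration at the CH(CH2OH) and C(OH) carbons, so the single monomer 19 serves for both; 1, 4 and 5 are taken as catalogue compounds.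

**Route**

Step 1
Reactants: 1 5-bromovanillin
Product: 2 4-(benzyloxy)-3-bromo-5-methoxybenzaldehyde
Conditions: BnBr, K2CO3, DMF, 60 °C
Reagents that add atoms: benzyl bromide BrCc1ccccc1
Why: Williamson ether synthesis on the phenoxide; the benzyl ether is stable to every later basic, Lewis-acidic and hydride step and leaves with the other three benzyl groups at the end.

Step 2
Reactants: 2 4-(benzyloxy)-3-bromo-5-methoxybenzaldehyde
Product: 3 4-(benzyloxy)-3-bromo-5-methoxybenzoic acid
Conditions: NaClO2, NaH2PO4, 2-methyl-2-butene, tBuOH–H2O, rt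
Reagents that add atoms: sodium chlorite [Na+].[O-]Cl=O
Why: Pinnick oxidation converts the aryl aldehyde to the acid without touching the aryl bromide or the benzyl ether, the alkene scavenging hypochlorous acid.

Step 3
Reactants: 4 [4-(benzyloxy)-3-methoxyphenyl]boronic acid; 5 ethyl 2-(bromomethyl)prop-2-enoate
Product: 6 ethyl 2-(ArG-methyl)prop-2-enoate
Conditions: Pd(PPh3)4 (3 mol%), K2CO3, THF–H2O, 60 °C
Reagents that add atoms: none
Why: Suzuki–Miyaura-type allyl–aryl coupling through a symmetrical 2-(ethoxycarbonyl)allyl palladium intermediate, so that either allyl terminus gives the same 2-benzylacrylate.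

Step 4
Reactants: 6 ethyl 2-(ArG-methyl)prop-2-enoate
Product: 7 2-(ArG-methyl)prop-2-en-1-ol
Conditions: iBu2AlH (2.2 equiv), CH2Cl2, −78 °C
Reagents that add atoms: none
Why: 1,2-reduction of the acrylate ester by the aluminium hydride gives the 2-substituted allylic alcohol required for the asymmetric epoxidation.

Step 5
Reactants: 7 2-(ArG-methyl)prop-2-en-1-ol
Product: 8 [(2S)-2-(ArG-methyl)oxiran-2-yl]methanol
Conditions: Ti(OiPr)4 (10 mol%), L-(+)-diethyl tartrate (12 mol%), tBuOOH, 4 Å MS, CH2Cl2, −20 °C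
Reagents that add atoms: tert-butyl hydroperoxide CC(C)(C)OO
Why: Sharpless asymmetric epoxidation; with the L-(+)-tartrate oxygen is delivered to the same olefin face as in the allyl alcohol → (S)-glycidol case, which sets the (S) quaternary centre that becomes C4 of both halves, catalytic titanium and low temperature limiting opening of the 2,2-disubstituted epoxide.

Step 6
Reactants: 8 [(2S)-2-(ArG-methyl)oxiran-2-yl]methanol
Product: 9 (2R)-2-(ArG-methyl)oxirane-2-carbaldehyde
Conditions: Dess–Martin periodinane, pyridine, CH2Cl2, 0 °C → rt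
Reagents that add atoms: none
Why: Dess–Martin oxidation under buffered, non-basic conditions avoids Payne-type scrambling of the epoxy alcohol, and the fully substituted α-carbon cannot epimerise (the descriptor changes only through priority order).

Step 7
Reactants: 9 (2R)-2-(ArG-methyl)oxirane-2-carbaldehyde
Product: 10 (2S)-2-(ArG-methyl)-2-ethenyloxirane
Conditions: Ph3PCH3Br, KN(SiMe3)2, THF, 0 °C; then 9, −78 °C → 0 °C
Reagents that add atoms: methyltriphenylphosphonium bromide C[P+](c1ccccc1)(c1ccccc1)c1ccccc1.[Br-]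
Why: Wittig methylenation of the non-enolisable epoxy aldehyde installs the vinyl group (future C3) on the stereocentre without touching it.

Step 8
Reactants: 10 (2S)-2-(ArG-methyl)-2-ethenyloxirane; 3 4-(benzyloxy)-3-bromo-5-methoxybenzoic acid
Product: 11 (2S)-2-(ArG-methyl)-2-hydroxybut-3-en-1-yl 4-(benzyloxy)-3-bromo-5-methoxybenzoate
Conditions: Cs2CO3 (0.2 equiv), DMF, 70 °C
Reagents that add atoms: none
Why: base-catalysed SN2 opening of the epoxide by the carboxylate at the unsubstituted CH2 joins the two fragments as the aroate of the future C5 oxygen and frees the tertiary C4 hydroxyl, the quaternary centre not being involved.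

Step 9
Reactants: 11 hydroxy ester
Product: 12 (2S)-2-(ArG-methyl)-2-(triethylsilyloxy)but-3-en-1-yl 4-(benzyloxy)-3-bromo-5-methoxybenzoate
Conditions: Et3SiOTf, 2,6-lutidine, CH2Cl2, −78 °C → 0 °C
Reagents that add atoms: triethylsilyl trifluoromethanesulfonate CC[Si](CC)(CC)OS(=O)(=O)C(F)(F)F
Why: silylation of the hindered tertiary alcohol with the silyl triflate masks the hydroxyl that would otherwise quench the titanium alkylidene of step 10 and react with the formylating agent of step 11.

Step 10
Reactants: 12 silyl-protected vinyl aroate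
Product: 14 (3S)-5-ArBr-3-(ArG-methyl)-3-(triethylsilyloxy)-2,3-dihydrofuran, via titanium alkylidene 13 (not isolated)
Conditions: TiCl4, TMEDA, Zn, PbCl2 (cat.), CH3CHBr2, THF–CH2Cl2, 0 °C → 65 °C
Reagents that add atoms: none
Why: The titanium ethylidene made in the flask exchanges with the only unhindered alkene, the terminal vinyl group on C4, by [2+2]/retro-[2+2] (propene leaves) to give alkylidene 13, whose carbon C3 adds across the aroate C=O five atoms away, and collapse of the oxatitanacyclobutane expels the titanium oxo unit and leaves the C2=C3 enol ether. The closest known reaction type is the olefinic-ester cyclisation with Takai–Utimoto-type titanium alkylidenes (ring-closing ester olefination–metathesis), which converts esters of alkenols into five- to seven-membered cyclic enol ethers. One ring is closed, the 4,5-dihydrofuran O1–C2–C3–C4–C5, through the C2=C3 bond in a ring-closing carbonyl–olefin metathesis mode. No new stereocentre arises: the quaternary, silyl-protected C4 centre has no acidic hydrogen and keeps its (S) configuration, and the planar C2=C3 unit is what the face-selective hydrogenation of step 13 needs. The step needs ring closure to win over simple ethylidenation of the ester and over attack on the C–Br bond: the ethylidene reagent reacts faster with a monosubstituted alkene than with a conjugated aroate, the ring being formed is five-membered, and aryl bromides, silyl ethers and benzyl ethers are inert to the zinc/titanium reagent at this temperature.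

Step 11
Reactants: 14 dihydrofuran silyl ether
Product: 16 (4S)-2-ArBr-4-(ArG-methyl)-4-(triethylsilyloxy)-4,5-dihydrofuran-3-carbaldehyde, via iminium chloride 15 (not isolated)
Conditions: (chloromethylene)dimethyliminium chloride, 2,6-lutidine, CH2Cl2, 0 °C; then aq. NaHCO3
Reagents that add atoms: (chloromethylene)dimethyliminium chloride C[N+](C)=CCl.[Cl-]; water O
Why: Vilsmeier–Haack formylation of the electron-rich enol ether at its β-carbon C3 (attack gives the aryl- and oxygen-stabilised C2 cation, loss of H3 restores the double bond) brings in the last carbon as a vinylogous formate, the lutidine taking up the HCl that would otherwise protonate the enol ether.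

Step 12
Reactants: 16 dihydrofuran carbaldehyde
Product: 18 (3S)-5-ArBr-3-(ArG-methyl)-4-(hydroxymethyl)-2,3-dihydrofuran-3-ol, via silyl-protected allylic alcohol 17 (not isolated)
Conditions: iBu2AlH, CH2Cl2, −78 °C; aq. potassium sodium tartrate; then Bu4NF, THF, 0 °C
Reagents that add atoms: none
Why: aprotic 1,2-reduction of the aldehyde followed by fluoride desilylation keeps the acid-labile hydroxymethyl enol ether under non-acidic conditions throughout and frees the tertiary hydroxyl that directs step 13.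

Step 13
Reactants: 18 dihydrofuran diol
Product: 19 (3S,4R,5R)-5-ArBr-3-(ArG-methyl)-4-(hydroxymethyl)oxolan-3-ol
Conditions: [Ir(cod)(PCy3)(py)]PF6 (5 mol%), H2 (1 atm), CH2Cl2, 0 °C → rt
Reagents that add atoms: none
Why: hydroxyl-directed homogeneous hydrogenation, in which the cationic iridium is held by the tertiary C4–OH (the primary CH2OH can chelate from the same side) and adds both hydrogens to that face of the tetrasubstituted C2=C3, so that C2-aryl, C3-CH2OH and C4-arylmethyl end up mutually cis, while the aryl bromide and benzyl ethers are not touched.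

Step 14
Reactants: 19 bromo-oxolane (one part of the batch)
Product: 20 (2S,3S,4S)-6-(benzyloxy)-4-ArBr-2,3-bis(hydroxymethyl)-7-methoxy-1,2,3,4-tetrahydronaphthalen-2-ol
Conditions: CF3CO2H (3 equiv), CH2Cl2, 0 °C
Reagents that add atoms: none
Why: intramolecular Friedel–Crafts alkylation in which acid ionises the benzylic C2–O1 bond to a para-alkoxybenzyl cation that is captured by the arylmethyl ring para to its methoxy group (six-membered ring), the old C2 configuration being erased and the new centre set with the aryl group pseudo-equatorial and trans to the neighbouring CH2OH, as in the olivil → cycloolivil isomerisation.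

Step 15
Reactants: 19 bromo-oxolane (other part of the batch)
Product: 21 (3S,4R,5R)-5-[4-(benzyloxy)-3-methoxy-5-(4,4,5,5-tetramethyl-1,3,2-dioxaborolan-2-yl)phenyl]-3-(ArG-methyl)-4-(hydroxymethyl)oxolan-3-ol
Conditions: B2pin2, PdCl2(dppf) (5 mol%), KOAc, 1,4-dioxane, 90 °C
Reagents that add atoms: bis(pinacolato)diboron CC1(C)OB(OC1(C)C)B1OC(C)(C)C(C)(C)O1
Why: Miyaura borylation of the aryl bromide under weakly basic conditions that leave the free alcohols and the base-stable benzylic ether untouched.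

Step 16
Reactants: 21 oxolane boronate; 20 bromo-tetralin
Product: 22 tetrabenzyl ether of the target
Conditions: Pd(OAc)2 (5 mol%), SPhos (10 mol%), K3PO4, toluene–H2O, 80 °C
Reagents that add atoms: none
Why: Suzuki–Miyaura coupling of two ortho-alkoxy partners with a bulky biarylphosphine ligand forms the 5,5′-biaryl bond, which carries only two ortho substituents and so is not a stereogenic axis, while the free hydroxyls and all six stereocentres are unaffected by the basic conditions.

Step 17
Reactants: 22 tetrabenzyl ether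
Product: 23 target CNP0344108.1
Conditions: H2 (1 atm), Pd/C (10%), EtOAc–MeOH, rt
Reagents that add atoms: none
Why: hydrogenolysis of the four aryl benzyl ethers, which cleave much faster than the benzylic C–O bond of the 2-aryloxolane, so the reaction is stopped after uptake of four equivalents of hydrogen.

**Compound list**

1 | 5-bromovanillin (3-bromo-4-hydroxy-5-methoxybenzaldehyde) | COc1cc(C=O)cc(Br)c1O | starting material
2 | 4-(benzyloxy)-3-bromo-5-methoxybenzaldehyde | COc1cc(C=O)cc(Br)c1OCc1ccccc1 | intermediate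
3 | 4-(benzyloxy)-3-bromo-5-methoxybenzoic acid | COc1cc(C(=O)O)cc(Br)c1OCc1ccccc1 | intermediate
4 | [4-(benzyloxy)-3-methoxyphenyl]boronic acid | COc1cc(B(O)O)ccc1OCc1ccccc1 | starting material
5 | ethyl 2-(bromomethyl)prop-2-enoate | CCOC(=O)C(=C)CBr | starting material
6 | ethyl 2-{[4-(benzyloxy)-3-methoxyphenyl]methyl}prop-2-enoate | CCOC(=O)C(=C)Cc1ccc(OCc2ccccc2)c(OC)c1 | intermediate
7 | 2-{[4-(benzyloxy)-3-methoxyphenyl]methyl}prop-2-en-1-ol | OCC(=C)Cc1ccc(OCc2ccccc2)c(OC)c1 | intermediate
8 | [(2S)-2-{[4-(benzyloxy)-3-methoxyphenyl]methyl}oxiran-2-yl]methanol | COc1cc(C[C@@]2(CO)OC2)ccc1OCc1ccccc1 | intermediate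
9 | (2R)-2-{[4-(benzyloxy)-3-methoxyphenyl]methyl}oxirane-2-carbaldehyde | COc1cc(C[C@@]2(C=O)OC2)ccc1OCc1ccccc1 | intermediate
10 | (2S)-2-{[4-(benzyloxy)-3-methoxyphenyl]methyl}-2-ethenyloxirane | COc1cc(C[C@@]2(C=C)OC2)ccc1OCc1ccccc1 | intermediate
11 | (2S)-2-{[4-(benzyloxy)-3-methoxyphenyl]methyl}-2-hydroxybut-3-en-1-yl 4-(benzyloxy)-3-bromo-5-methoxybenzoate | COc1cc(C[C@@](COC(=O)c2cc(OC)c(OCc3ccccc3)c(Br)c2)(C=C)O)ccc1OCc1ccccc1 | intermediate
12 | (2S)-2-{[4-(benzyloxy)-3-methoxyphenyl]methyl}-2-[(triethylsilyl)oxy]but-3-en-1-yl 4-(benzyloxy)-3-bromo-5-methoxybenzoate | COc1cc(C[C@@](COC(=O)c2cc(OC)c(OCc3ccccc3)c(Br)c2)(C=C)O[Si](CC)(CC)CC)ccc1OCc1ccccc1 | intermediate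
13 | dichlorotitanium alkylidene of 12 (Ti=CH in place of the vinyl CH=CH2; C4 configuration as in 12) | COc1cc(C[C@@](COC(=O)c2cc(OC)c(OCc3ccccc3)c(Br)c2)(C=[Ti](Cl)Cl)O[Si](CC)(CC)CC)ccc1OCc1ccccc1 | intermediate (not isolated)
14 | (3S)-5-[4-(benzyloxy)-3-bromo-5-methoxyphenyl]-3-{[4-(benzyloxy)-3-methoxyphenyl]methyl}-3-[(triethylsilyl)oxy]-2,3-dihydrofuran | COc1cc(C[C@@]2(O[Si](CC)(CC)CC)COC(c3cc(OC)c(OCc4ccccc4)c(Br)c3)=C2)ccc1OCc1ccccc1 | intermediate
15 | N-{[(4S)-2-[4-(benzyloxy)-3-bromo-5-methoxyphenyl]-4-{[4-(benzyloxy)-3-methoxyphenyl]methyl}-4-[(triethylsilyl)oxy]-4,5-dihydrofuran-3-yl]methylidene}-N-methylmethanaminium chloride | COc1cc(C[C@@]2(O[Si](CC)(CC)CC)COC(c3cc(OC)c(OCc4ccccc4)c(Br)c3)=C2C=[N+](C)C)ccc1OCc1ccccc1.[Cl-] | intermediate (not isolated)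
16 | (4S)-2-[4-(benzyloxy)-3-bromo-5-methoxyphenyl]-4-{[4-(benzyloxy)-3-methoxyphenyl]methyl}-4-[(triethylsilyl)oxy]-4,5-dihydrofuran-3-carbaldehyde | COc1cc(C[C@@]2(O[Si](CC)(CC)CC)COC(c3cc(OC)c(OCc4ccccc4)c(Br)c3)=C2C=O)ccc1OCc1ccccc1 | intermediate
17 | [(4S)-2-[4-(benzyloxy)-3-bromo-5-methoxyphenyl]-4-{[4-(benzyloxy)-3-methoxyphenyl]methyl}-4-[(triethylsilyl)oxy]-4,5-dihydrofuran-3-yl]methanol | COc1cc(C[C@@]2(O[Si](CC)(CC)CC)COC(c3cc(OC)c(OCc4ccccc4)c(Br)c3)=C2CO)ccc1OCc1ccccc1 | intermediate (not isolated)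
18 | (3S)-5-[4-(benzyloxy)-3-bromo-5-methoxyphenyl]-3-{[4-(benzyloxy)-3-methoxyphenyl]methyl}-4-(hydroxymethyl)-2,3-dihydrofuran-3-ol | COc1cc(C[C@@]2(O)COC(c3cc(OC)c(OCc4ccccc4)c(Br)c3)=C2CO)ccc1OCc1ccccc1 | intermediate
19 | (3S,4R,5R)-5-[4-(benzyloxy)-3-bromo-5-methoxyphenyl]-3-{[4-(benzyloxy)-3-methoxyphenyl]methyl}-4-(hydroxymethyl)oxolan-3-ol | COc1cc(C[C@@]2(O)CO[C@@H](c3cc(OC)c(OCc4ccccc4)c(Br)c3)[C@H]2CO)ccc1OCc1ccccc1 | intermediate
20 | (2S,3S,4S)-6-(benzyloxy)-4-[4-(benzyloxy)-3-bromo-5-methoxyphenyl]-2,3-bis(hydroxymethyl)-7-methoxy-1,2,3,4-tetrahydronaphthalen-2-ol | COc1cc([C@H]2c3cc(OCc4ccccc4)c(OC)cc3C[C@@](O)(CO)[C@@H]2CO)cc(Br)c1OCc1ccccc1 | intermediate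
21 | (3S,4R,5R)-5-[4-(benzyloxy)-3-methoxy-5-(4,4,5,5-tetramethyl-1,3,2-dioxaborolan-2-yl)phenyl]-3-{[4-(benzyloxy)-3-methoxyphenyl]methyl}-4-(hydroxymethyl)oxolan-3-ol | COc1cc(C[C@@]2(O)CO[C@@H](c3cc(OC)c(OCc4ccccc4)c(B4OC(C)(C)C(C)(C)O4)c3)[C@H]2CO)ccc1OCc1ccccc1 | intermediate
22 | (3S,4R,5R)-5-{2,2′-bis(benzyloxy)-5′-[(1S,2S,3S)-7-(benzyloxy)-3-hydroxy-2,3-bis(hydroxymethyl)-6-methoxy-1,2,3,4-tetrahydronaphthalen-1-yl]-3,3′-dimethoxybiphenyl-5-yl}-3-{[4-(benzyloxy)-3-methoxyphenyl]methyl}-4-(hydroxymethyl)oxolan-3-ol | COc1cc(C[C@@]2(O)CO[C@@H](c3cc(OC)c(OCc4ccccc4)c(-c4cc([C@H]5c6cc(OCc7ccccc7)c(OC)cc6C[C@@](O)(CO)[C@@H]5CO)cc(OC)c4OCc4ccccc4)c3)[C@H]2CO)ccc1OCc1ccccc1 | intermediate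
23 | CNP0344108.1, (3S,4R,5R)-5-{5′-[(1S,2S,3S)-3,7-dihydroxy-2,3-bis(hydroxymethyl)-6-methoxy-1,2,3,4-tetrahydronaphthalen-1-yl]-2,2′-dihydroxy-3,3′-dimethoxybiphenyl-5-yl}-3-[(4-hydroxy-3-methoxyphenyl)methyl]-4-(hydroxymethyl)oxolan-3-ol | COc1cc(C[C@@]2(O)CO[C@@H](c3cc(OC)c(O)c(-c4cc([C@H]5c6cc(O)c(OC)cc6C[C@@](O)(CO)[C@@H]5CO)cc(OC)c4O)c3)[C@H]2CO)ccc1O | target

**Step count and risks**

Total step count: 17. Longest linear sequence: 14 steps (steps 3 to 13, then 15 or 14, then 16 and 17).

Steps most likely to fail: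

Step 10. The titanium reagent may ethylidenate the ester without closing the ring, because exchange with a vinyl group next to a quaternary carbon is slow, or the zinc/titanium mixture may reduce the aryl C–Br bond. Fallback: the ester of 12 is methylenated without zinc (Cp2TiMe2, toluene, 70 °C) to the acyclic 1-arylvinyl ether triethyl{[(2S)-1-({1-[4-(benzyloxy)-3-bromo-5-methoxyphenyl]ethenyl}oxy)-2-{[4-(benzyloxy)-3-methoxyphenyl]methyl}but-3-en-2-yl]oxy}silane F1. F1 is then closed by olefin metathesis with the second-generation Grubbs catalyst (toluene, 70 °C): the ruthenium alkylidene forms at the vinyl group and closes onto the enol ether with loss of ethene. This comes back to the route at 14.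

Step 13. The acid-labile hydroxymethyl enol ether may ionise on the acidic iridium hydride, the primary allylic alcohol may isomerise to the aldehyde, or hydrogen delivery to the tetrasubstituted alkene may be slow and poorly face-selective. Fallback by ionic hydrogenation: the primary alcohol of 18 is silylated (tBuMe2SiCl, imidazole, DMF) to (3S)-5-[4-(benzyloxy)-3-bromo-5-methoxyphenyl]-3-{[4-(benzyloxy)-3-methoxyphenyl]methyl}-4-{[(tert-butyldimethylsilyl)oxy]methyl}-2,3-dihydrofuran-3-ol F2. F2 is treated with Et3SiH and CF3CO2H in CH2Cl2 at −78 °C. Reversible protonation at C3 gives the 2-aryl oxocarbenium ion, and hydride adds to C2 anti to the C3 substituent. This is fastest for the C3 epimer whose CH2OSi group is cis to the arylmethyl group, because only that ion has one open face. The expected product is the all-cis (3S,4R,5R)-5-[4-(benzyloxy)-3-bromo-5-methoxyphenyl]-3-{[4-(benzyloxy)-3-methoxyphenyl]methyl}-4-{[(tert-butyldimethylsilyl)oxy]methyl}oxolan-3-ol F3, and Bu4NF then returns the route to 19.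

Step 11. The HCl released may protonate the enol ether or cleave the silyl ether faster than formylation occurs at the hindered C3 next to the quaternary carbon. Fallback by acylation under basic conditions: 14 is treated with trichloroacetyl chloride and pyridine (CH2Cl2, 0 °C) to give 1-[(4S)-2-[4-(benzyloxy)-3-bromo-5-methoxyphenyl]-4-{[4-(benzyloxy)-3-methoxyphenyl]methyl}-4-[(triethylsilyl)oxy]-4,5-dihydrofuran-3-yl]-2,2,2-trichloroethan-1-one F4. Haloform-type cleavage with NaOMe in MeOH gives methyl (4S)-2-[4-(benzyloxy)-3-bromo-5-methoxyphenyl]-4-{[4-(benzyloxy)-3-methoxyphenyl]methyl}-4-[(triethylsilyl)oxy]-4,5-dihydrofuran-3-carboxylate F5. Reduction with iBu2AlH at −78 °C then comes back to the route at 17, which is desilylated to 18 as in step 12.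

**Further compounds**

F1 | step 10 | triethyl{[(2S)-1-({1-[4-(benzyloxy)-3-bromo-5-methoxyphenyl]ethenyl}oxy)-2-{[4-(benzyloxy)-3-methoxyphenyl]methyl}but-3-en-2-yl]oxy}silane | COc1cc(C[C@@](COC(=C)c2cc(OC)c(OCc3ccccc3)c(Br)c2)(C=C)O[Si](CC)(CC)CC)ccc1OCc1ccccc1
F2 | step 13 | (3S)-5-[4-(benzyloxy)-3-bromo-5-methoxyphenyl]-3-{[4-(benzyloxy)-3-methoxyphenyl]methyl}-4-{[(tert-butyldimethylsilyl)oxy]methyl}-2,3-dihydrofuran-3-ol | COc1cc(C[C@@]2(O)COC(c3cc(OC)c(OCc4ccccc4)c(Br)c3)=C2CO[Si](C)(C)C(C)(C)C)ccc1OCc1ccccc1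
F3 | step 13 | (3S,4R,5R)-5-[4-(benzyloxy)-3-bromo-5-methoxyphenyl]-3-{[4-(benzyloxy)-3-methoxyphenyl]methyl}-4-{[(tert-butyldimethylsilyl)oxy]methyl}oxolan-3-ol | COc1cc(C[C@@]2(O)CO[C@@H](c3cc(OC)c(OCc4ccccc4)c(Br)c3)[C@H]2CO[Si](C)(C)C(C)(C)C)ccc1OCc1ccccc1
F4 | step 11 | 1-[(4S)-2-[4-(benzyloxy)-3-bromo-5-methoxyphenyl]-4-{[4-(benzyloxy)-3-methoxyphenyl]methyl}-4-[(triethylsilyl)oxy]-4,5-dihydrofuran-3-yl]-2,2,2-trichloroethan-1-one | COc1cc(C[C@@]2(O[Si](CC)(CC)CC)COC(c3cc(OC)c(OCc4ccccc4)c(Br)c3)=C2C(=O)C(Cl)(Cl)Cl)ccc1OCc1ccccc1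
F5 | step 11 | methyl (4S)-2-[4-(benzyloxy)-3-bromo-5-methoxyphenyl]-4-{[4-(benzyloxy)-3-methoxyphenyl]methyl}-4-[(triethylsilyl)oxy]-4,5-dihydrofuran-3-carboxylate | COc1cc(C[C@@]2(O[Si](CC)(CC)CC)COC(c3cc(OC)c(OCc4ccccc4)c(Br)c3)=C2C(=O)OC)ccc1OCc1ccccc1
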